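**Strategy.** The route rests on cutting the carbocycle of the isochromene core at C5–C6 and at C8–C8a. This exposes the pyran ring as a 4-methylpyrylium, whose anhydrobase is nucleophilic at the exocyclic carbon (C5) and at the enol-ether β-carbon (C8a). C6–C7–C8 becomes an acetoxy(methyl)malonyl unit, in which C7 is stereogenic only because its two carbonyl groups differ. In one pot the acid chloride end acylates C5 and the silver-activated thioester end acylates C8a, which closes the carbocycle and carries the malonyl configuration unchanged into C7. The precursors are the 2-dienyl-4-methylpyrylium salt 9 and the (R)-acid chloride/S-ethyl thioester 15, made from (S)-lactic acid. Chlorination at C5 completes the synthesis.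

Key step: step 8

Remark: a metal salt (enolate, alkoxide) of a numbered compound counts as that compound. The malonyl centre keeps one arrangement in space from 12 to 19; its CIP descriptor changes only with the ranking of its two acyl groups (S in 12–14, R in 15, S in 17 and 18, R in 19). The malonyl unit is built on the pivalaldehyde acetal of (S)-lactic acid so that its configuration comes from a diastereoselective step and no ester must be cleaved beside the thioester. 2-Methyl-4H-pyran-4-one, 2-(triphenylphosphoranylidene)propanal and S-ethyl chlorothioformate are taken as commercial.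

**Step 1**
Reactants: 1 (S)-2-methylbutan-1-ol
Product: 3 (2E,4S)-2,4-dimethylhex-2-enal, via (S)-2-methylbutanal 2 (not isolated)
Conditions: TEMPO (cat.), PhI(OAc)2, CH2Cl2, 0 → 23 °C; then Ph3P=C(Me)CHO, toluene, 60 °C
Reagents that add atoms: 2-(triphenylphosphoranylidene)propanal, CC(C=O)=P(c1ccccc1)(c1ccccc1)c1ccccc1
Why: A TEMPO/PhI(OAc)2 oxidation followed in the same flask by a Wittig olefination with a formyl-stabilised ylide should give the trisubstituted (E)-enal, the non-basic medium sparing the α-stereocentre of aldehyde 2, which is never handled.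

**Step 2**
Reactants: 4 2-methyl-4H-pyran-4-one; 3 (2E,4S)-2,4-dimethylhex-2-enal
Product: 7 2-[(1E,3E,5S)-3,5-dimethylhepta-1,3-dien-1-yl]-4H-pyran-4-one, via aldol adduct 5 (not isolated), via mesylate 6 (not isolated)
Conditions: LiHMDS (1.0 equiv), THF, −78 °C; 3; then MsCl, −78 → 0 °C; DBU, 0 → 23 °C
Reagents that add atoms: none
Why: In a vinylogous aldol condensation the 2-methyl group of the γ-pyranone is deprotonated to the extended enolate, which adds 1,2 to the enal at −78 °C faster than it can deprotonate the γ-position, and mesylation with E1cB elimination should give the conjugated (E)-alkene; the carbinol centre of 5 forms as a mixture and is removed again.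

**Step 3**
Reactants: 7 2-[(1E,3E,5S)-3,5-dimethylhepta-1,3-dien-1-yl]-4H-pyran-4-one
Product: 9 4-methyl-2-[(1E,3E,5S)-3,5-dimethylhepta-1,3-dien-1-yl]pyrylium tetrafluoroborate, via pyranol 8 (not isolated)
Conditions: MeMgBr, THF, −78 → −20 °C; cold H2O quench, Et2O extraction; then HBF4·OEt2, Et2O, −20 → 0 °C, filtration under Ar
Reagents that add atoms: methylmagnesium bromide, C[Mg]Br; tetrafluoroboric acid (diethyl ether complex), [H+].F[B-](F)(F)F
Why: Carbonyl addition of a Grignard reagent to the vinylogous-ester carbonyl of a 4-pyranone and acid-induced ionisation of the doubly allylic tertiary alcohol is the classical pyranone-to-4-alkylpyrylium conversion; the cation is aromatic, so the carbinol centre of 8 is irrelevant, and the salt should precipitate from ether.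

**Step 4**
Reactants: 10 (S)-lactic acid
Product: 11 (2S,5S)-2-tert-butyl-5-methyl-1,3-dioxolan-4-one
Conditions: t-BuCHO, TsOH·H2O (cat.), H2SO4 (cat.), pentane, reflux, Dean–Stark; crystallisation from pentane, −78 °C
Reagents that add atoms: pivalaldehyde, CC(C)(C)C=O
Why: Acid-catalysed acetalisation with azeotropic removal of water (Seebach's self-regeneration of stereocentres) should favour the cis acetal, the new acetal centre C2 being set relative to C5 of lactic acid by the preference of both substituents for the same, less hindered side of the ring, and crystallisation removes the trans isomer, whose level limits the enantiomeric purity of 15.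

**Step 5**
Reactants: 11 (2S,5S)-2-tert-butyl-5-methyl-1,3-dioxolan-4-one
Product: 12 S-ethyl (2S,4S)-2-tert-butyl-4-methyl-5-oxo-1,3-dioxolane-4-carbothioate
Conditions: LDA, THF, −78 °C; then cannulation into EtSC(O)Cl, THF, −78 °C
Reagents that add atoms: S-ethyl chlorothioformate, CCSC(Cl)=O
Why: The lithium enolate of the dioxolanone is attacked on carbon from the face opposite to the tert-butyl group (C-acylation of an ester enolate under 1,3-induction from the acetal centre), so the thiocarboxyl group takes the place of the former hydrogen and the quaternary centre is set with the lactone carbonyl and the thioester as two different acyl groups.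

**Step 6**
Reactants: 12 S-ethyl (2S,4S)-2-tert-butyl-4-methyl-5-oxo-1,3-dioxolane-4-carbothioate
Product: 13 (2S)-3-(ethylsulfanyl)-2-hydroxy-2-methyl-3-oxopropanoic acid
Conditions: TFA/H2O (9:1), 23 °C; evaporation with toluene
Reagents that add atoms: none
Why: Acid hydrolysis of the acylal frees the hydroxy acid and pivalaldehyde, which carries off the oxygen of the water; an S-alkyl thioester is stable to aqueous acid, the half-thioester acid should not decarboxylate at room temperature without base, and the quaternary centre is not touched.

**Step 7**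
Reactants: 13 (2S)-3-(ethylsulfanyl)-2-hydroxy-2-methyl-3-oxopropanoic acid
Product: 15 S-ethyl (2R)-2-acetoxy-3-chloro-2-methyl-3-oxopropanethioate, via acetoxy acid 14 (not isolated)
Conditions: AcCl (neat), 23 → 45 °C; evaporation; then (COCl)2, DMF (cat.), CH2Cl2, 0 → 23 °C
Reagents that add atoms: acetyl chloride, CC(Cl)=O; oxalyl chloride, O=C(Cl)C(Cl)=O
Why: Neat acetyl chloride acetylates tertiary α-hydroxy acids without base, as in the preparation of 2-acetoxyisobutyryl chloride, and oxalyl chloride with catalytic DMF then gives the acid chloride; the quaternary carbon can neither enolise nor form a ketene, and the thioester is inert to both reagents.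

**Step 8**
Reactants: 9 4-methyl-2-[(1E,3E,5S)-3,5-dimethylhepta-1,3-dien-1-yl]pyrylium tetrafluoroborate; 15 S-ethyl (2R)-2-acetoxy-3-chloro-2-methyl-3-oxopropanethioate
Product: 18 5-deschlorosclerotiorin, via methylene-pyran 16 (not isolated), via acylmethylene-pyran 17 (not isolated)
Conditions: i-Pr2NEt (2.2 equiv), CH2Cl2, −78 °C; 15 (1.05 equiv), −78 → −30 °C; then AgOTf (2.5 equiv), 2,6-di-tert-butyl-4-methylpyridine (1.5 equiv), −30 → 23 °C, dark
Reagents that add atoms: none
Why: Proposed new method: the amine converts 9 into methylene-pyran 16, whose exocyclic carbon (C5) attacks the acid chloride of 15, and a second deprotonation gives the push–pull acylmethylene-pyran 17; silver(I) then binds the thioester sulfur, the enol-ether β-carbon C8a adds to the activated carbonyl, and loss of silver thiolate and of the C8a proton gives the vinylogous ester 18. The closest known reactions are the C-acylation of 4-methylpyrylium anhydrobases by acid chlorides, the [3+3] cyclisation of 1,3-dinucleophiles with 2,2-disubstituted malonyl dichlorides, and the thiophilic activation of thioesters for acyl transfer; joining them with two different acyl groups is the new element. The carbocycle closes by a 6-(enol-exo)-exo-trig acylation, the only reasonable ring size, because attack by C5 or by the enone oxygen would give four-membered rings. No stereocentre is formed: C7 is quaternary, cannot enolise or form a ketene, and its configuration follows solely from the order in which the two acyl groups react, which the large reactivity gap between an acid chloride and an unactivated S-alkyl thioester should fix. Two site selectivities are needed: C5 before any ring carbon, secured by the higher nucleophilicity of the exocyclic carbon (its acylation regenerates the aromatic pyrylium), and C8a instead of C4, which is the uncertain one because closure at C4 would give a cation stabilised by the dienyl group; it is expected to favour C8a because closure at C4 would force the C8 carbonyl and the quaternary C7 against the dienyl group on C3, while C8a is flanked only by C1–H and the mobile exocyclic double bond of 17 lets both rotamers interconvert. Complete conversion of 9 into neutral 16 at −78 °C before the acylation also removes the cation whose remote C5′–H is weakly acidic, so the side-chain stereocentre should be kept.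

**Step 9**
Reactants: 18 5-deschlorosclerotiorin
Product: 19 sclerotiorin
Conditions: NCS (1.05 equiv), MeCN, 0 → 23 °C
Reagents that add atoms: N-chlorosuccinimide, O=C1CCC(=O)N1Cl
Why: Electrophilic chlorination of the vinylogous ester by addition–elimination should occur at C5, the α-carbon of the O2–C3=C4–C4a=C5–C6=O push–pull system and the only unsubstituted position next to a carbonyl group, as in the halogenation of azaphilones; the acetate, the diene and both stereocentres are not involved.

**Compound list**
1 | (S)-2-methylbutan-1-ol | CC[C@H](C)CO | starting material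
2 | (S)-2-methylbutanal | CC[C@H](C)C=O | intermediate (not isolated)
3 | (2E,4S)-2,4-dimethylhex-2-enal | CC[C@H](C)/C=C(C)/C=O | intermediate
4 | 2-methyl-4H-pyran-4-one | CC1=CC(=O)C=CO1 | starting material
5 | 2-[(3E,5S)-2-hydroxy-3,5-dimethylhept-3-en-1-yl]-4H-pyran-4-one (both carbinol epimers) | CC[C@H](C)/C=C(C)/C(O)CC1=CC(=O)C=CO1 | intermediate (not isolated)
6 | (3E,5S)-3,5-dimethyl-1-(4-oxo-4H-pyran-2-yl)hept-3-en-2-yl methanesulfonate (both epimers) | CC[C@H](C)/C=C(C)/C(OS(C)(=O)=O)CC1=CC(=O)C=CO1 | intermediate (not isolated)
7 | 2-[(1E,3E,5S)-3,5-dimethylhepta-1,3-dien-1-yl]-4H-pyran-4-one | CC[C@H](C)/C=C(C)/C=C/C1=CC(=O)C=CO1 | intermediate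
8 | 2-[(1E,3E,5S)-3,5-dimethylhepta-1,3-dien-1-yl]-4-methyl-4H-pyran-4-ol (both C4 epimers) | CC[C@H](C)/C=C(C)/C=C/C1=CC(C)(O)C=CO1 | intermediate (not isolated)
9 | 4-methyl-2-[(1E,3E,5S)-3,5-dimethylhepta-1,3-dien-1-yl]pyrylium tetrafluoroborate | Cc1cc[o+]c(/C=C/C(C)=C/[C@@H](C)CC)c1.F[B-](F)(F)F | intermediate
10 | (S)-lactic acid | C[C@H](O)C(=O)O | starting material
11 | (2S,5S)-2-tert-butyl-5-methyl-1,3-dioxolan-4-one (cis) | C[C@@H]1O[C@H](C(C)(C)C)OC1=O | intermediate
12 | S-ethyl (2S,4S)-2-tert-butyl-4-methyl-5-oxo-1,3-dioxolane-4-carbothioate | C[C@]1(C(=O)SCC)O[C@H](C(C)(C)C)OC1=O | intermediate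
13 | (2S)-3-(ethylsulfanyl)-2-hydroxy-2-methyl-3-oxopropanoic acid | OC(=O)[C@](C)(O)C(=O)SCC | intermediate
14 | (2S)-2-acetoxy-3-(ethylsulfanyl)-2-methyl-3-oxopropanoic acid | OC(=O)[C@](C)(OC(C)=O)C(=O)SCC | intermediate (not isolated)
15 | S-ethyl (2R)-2-acetoxy-3-chloro-2-methyl-3-oxopropanethioate | ClC(=O)[C@](C)(OC(C)=O)C(=O)SCC | intermediate
16 | 2-[(1E,3E,5S)-3,5-dimethylhepta-1,3-dien-1-yl]-4-methylidene-4H-pyran | CC[C@H](C)/C=C(C)/C=C/C1=CC(=C)C=CO1 | intermediate (not isolated)
17 | S-ethyl (2S)-2-acetoxy-4-{2-[(1E,3E,5S)-3,5-dimethylhepta-1,3-dien-1-yl]-4H-pyran-4-ylidene}-2-methyl-3-oxobutanethioate | CC[C@H](C)/C=C(C)/C=C/C1=CC(=CC(=O)[C@](C)(OC(C)=O)C(=O)SCC)C=CO1 | intermediate (not isolated)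
18 | 5-deschlorosclerotiorin, (7S)-3-[(1E,3E,5S)-3,5-dimethylhepta-1,3-dien-1-yl]-7-methyl-6,8-dioxo-7,8-dihydro-6H-isochromen-7-yl acetate | CC[C@H](C)/C=C(C)/C=C/C1=CC2=CC(=O)[C@](C)(OC(C)=O)C(=O)C2=CO1 | intermediate
19 | sclerotiorin, (7R)-5-chloro-3-[(1E,3E,5S)-3,5-dimethylhepta-1,3-dien-1-yl]-7-methyl-6,8-dioxo-7,8-dihydro-6H-isochromen-7-yl acetate | CC[C@H](C)/C=C(C)/C=C/C1=CC2=C(Cl)C(=O)[C@](C)(OC(C)=O)C(=O)C2=CO1 | target

**Step count**
Total: 9 steps. Longest linear sequence: 6 steps (steps 4, 5, 6, 7, 8, 9 from (S)-lactic acid); the pyrylium branch is steps 1–3.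

**Steps most likely to fail**

Step 8 (Proposed new method). The ring closure may take place at C4 instead of C8a, the methylene-pyran may condense with itself or with remaining pyrylium, or the silver-activated thioester may fail to acylate the weakly nucleophilic enol-ether carbon. The fallback uses the established alkynylbenzaldehyde route to azaphilones; it sets out from enal 3 and comes back at 18. Horner–Wadsworth–Emmons olefination of 3 with diethyl [3-(trimethylsilyl)prop-2-yn-1-yl]phosphonate (LiHMDS, THF, −78 → 0 °C) should give trimethyl[(3E,5E,7S)-5,7-dimethylnona-3,5-dien-1-yn-1-yl]silane F1. K2CO3 in MeOH removes the silyl group to give (3E,5E,7S)-5,7-dimethylnona-3,5-dien-1-yne F2. Sonogashira coupling of F2 with 6-bromo-2,4-dihydroxy-3-methylbenzaldehyde (from formylation of 5-bromo-2-methylresorcinol) gives 6-[(3E,5E,7S)-5,7-dimethylnona-3,5-dien-1-yn-1-yl]-2,4-dihydroxy-3-methylbenzaldehyde F3. Copper-mediated enantioselective oxidative dearomatisation (Cu(I), a chiral diamine of the sparteine type, O2; the ligand enantiomer is chosen for the required face of C7) with cycloisomerisation of the vinylogous acid gives (7S)-3-[(1E,3E,5S)-3,5-dimethylhepta-1,3-dien-1-yl]-7-hydroxy-7-methyl-6H-isochromene-6,8(7H)-dione F4. Acetylation of F4 (Ac2O, DMAP) returns to 18.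

Step 3. The methyl nucleophile may add in a conjugate sense (at C6 of the pyranone or along the dienyl chain) instead of at the carbonyl group, and the α-unsubstituted pyrylium may be opened by water during isolation. The fallback sets out from 7 and comes back at 9: methylenation of the vinylogous-ester carbonyl with the Tebbe reagent (pyridine, THF/toluene, −40 → 0 °C) gives the methylene-pyran 16 directly by a titanium carbene [2+2] pathway that cannot add in a conjugate sense, and protonation of 16 with HBF4·OEt2 in ether at −40 °C gives 9. This fallback makes no compound outside the compound list (F0).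

Step 5. The enolate may be acylated on oxygen, may condense with itself on warming, or may attack the product. The fallback sets out from 11 and comes back at 12: the enolate (LDA, THF, −78 °C) is carboxylated with CO2 on the face opposite to the tert-butyl group to give (2S,4R)-2-tert-butyl-4-methyl-5-oxo-1,3-dioxolane-4-carboxylic acid F5, and Steglich thioesterification of F5 with ethanethiol (DCC, cat. DMAP, CH2Cl2, 0 °C) gives 12.

**Further compounds**
F1 | step 8 | trimethyl[(3E,5E,7S)-5,7-dimethylnona-3,5-dien-1-yn-1-yl]silane | CC[C@H](C)/C=C(C)/C=C/C#C[Si](C)(C)C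
F2 | step 8 | (3E,5E,7S)-5,7-dimethylnona-3,5-dien-1-yne | CC[C@H](C)/C=C(C)/C=C/C#C
F3 | step 8 | 6-[(3E,5E,7S)-5,7-dimethylnona-3,5-dien-1-yn-1-yl]-2,4-dihydroxy-3-methylbenzaldehyde | CC[C@H](C)/C=C(C)/C=C/C#Cc1cc(O)c(C)c(O)c1C=O
F4 | step 8 | (7S)-3-[(1E,3E,5S)-3,5-dimethylhepta-1,3-dien-1-yl]-7-hydroxy-7-methyl-6H-isochromene-6,8(7H)-dione | CC[C@H](C)/C=C(C)/C=C/C1=CC2=CC(=O)[C@](C)(O)C(=O)C2=CO1
F0 | step 3 | none | none
F5 | step 5 | (2S,4R)-2-tert-butyl-4-methyl-5-oxo-1,3-dioxolane-4-carboxylic acid | C[C@]1(C(=O)O)O[C@H](C(C)(C)C)OC1=O
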